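Readings and results stem from a simulated flask from invented constants, noise included.

I started from the clock.

| flask | electrophile | nucleophile | remark | time |
|---|---|---|---|---|
| south | 18 mM | 1.3 equiv | run made earlier |  |
| north | 24 mM | 1.3 equiv | run made earlier |  |
| cedar | 12 mM | 1.30 equiv |  | 2.5 h |
| larch | 12 mM | 2.00 equiv |  | 2.5 h |

| run | time / min | electrophile / % | target / % |
|---|---|---|---|
| south | 4.00 | 99 | 0 |
| south | 6.00 | 97 | 4 |
| south | 10.0 | 92 | 6 |
| south | 15.0 | 92 | 2 |
| south | 25.0 | 83 | 7 |
| south | 30.0 | 84 | 5 |
| south | 50.0 | 77 | 8 |
| north | 3.00 | 100 | 6 |
| north | 8.00 | 94 | 3 |
| north | 15.0 | 89 | 4 |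
| north | 25.0 | 83 | 8 |
| north | 30.0 | 80 | 8 |
| north | 40.0 | 74 | 10 |
| north | 50.0 | 70 | 8 |

(each reading ± 2 percentage points)

- the numbers in the tables scatter by 2 percentage points (one standard deviation)

1. part of the electrophile that has reacted at the end, cedar
2. part of the electrophile that has reacted at the end, larch
3. what raising the equivalents of nucleophile from its lowest to its highest value here does to the part of the electrophile that has reacted (changes below 5 percentage points count as none) (it rises / no change / it falls)

Time was the first setting I turned. I took nucleophile as held at its charge and let the electrophile fall by a steady fraction in each half-life, so I read that half-life from the last reading of each run: 133 min for south and 97.2 min for north. The electrophile charge came next. At equal equivalents north held more nucleophile than south, and the half-life I read for it was shorter by a factor of 1.37, close to the charge ratio of 1.33 given a scatter of 2 percentage points. The equivalents came last, and here the runs were silent, because both used 1.3 equiv, so I assumed that the electrophile reacts with nucleophile and that the half-life varies inversely with [nucleophile], the pseudo-first-order picture. Scaling both runs and averaging gave me for cedar an estimated half-life of the electrophile at charged nucleophile of 197 min, so 2.5 h counted 0.761 half-lives and I reckoned 41.1% reacted. For larch the same scaling gave an estimated half-life of 128 min, which counted 1.17 half-lives, and I reckoned 55.7% reacted.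

The forecast, slightly lower than my two figures, put cedar at 40% and larch at 54%, said of the equivalents that it rises, and judged: “Cedar is therefore robust, while larch is uncertain”.

The flask gave 40.7% for cedar and 55.6% for larch; on raising the equivalents, it rises, by 15 points.

    electrophile + target → side product (k = 0.860 M⁻¹ min⁻¹)
    electrophile + nucleophile → acid set free + target (k = 0.250 M⁻¹ min⁻¹)
    target ⇌ isomer of the product (K = 1.50, k = 0.0600 min⁻¹)
    nucleophile + acid set free ⇌ protonated nucleophile, settled at all times (K = 94000 M⁻¹)

At the end of larch, free nucleophile stood at 54.6% of its charge, so it had not stayed at the charge my half-life assumed. My two estimated half-lives, 197 min and 128 min, gave a reckoned step of 15 points from cedar to larch.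

For the neighbour of larch with 5.00 equiv of nucleophile, the same scaling gave an estimated half-life of 51.1 min, hence 2.94 half-lives in 2.5 h and a reckoned 86.9% reacted. The computed neighbour flask gave 87.8% reacted.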